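**Retrosynthetic overview**

- The target is tetrabromocatechol in which the bromine on C1 (para to the C4 hydroxyl) is replaced by CHO, so the only disconnection is the C1–C7 bond between the ring and the formyl carbon.
- The plan rests on one feature: at the ortho-quinone oxidation level (carbonyls on C4 and C5 of the target), C1 and C2 are the β-carbons of the bromo-enones O=C5–C6=C1 and O=C4–C3=C2. They are vinylogous acyl bromide carbons and are equivalent by symmetry.
- C7 is delivered as a formyl-anion equivalent, formaldehyde dimethylhydrazone, which displaces one of these two bromides by addition–elimination with net loss of HBr.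
- The hydrazone is made from formaldehyde and 1,1-dimethylhydrazine; after the coupling, the quinone is reduced to the catechol and the hydrazone is hydrolysed to the aldehyde.
- No ring is formed anywhere in the route: the six-membered carbocycle, both oxygens and the three remaining bromines are bought together as tetrabromo-1,2-benzoquinone.

Key step: step 2

Remark on numbering: in the steps below, the quinone and the compounds derived from it are numbered with the two oxygen-bearing carbons as C1 and C2, so the carbon that receives the new substituent is C5 (equivalent to C4 in the symmetric quinone); it becomes C1 of the target.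

**Route**

Step 1
Reactants: 1 formaldehyde (used as paraformaldehyde); 2 1,1-dimethylhydrazine
Product: 3 formaldehyde dimethylhydrazone
Conditions: paraformaldehyde (1.0 equiv) added in portions to neat 2, 0 °C to rt; KOH pellets; distillation from CaH2 under Ar
Reagents that add atoms: none
Why: Hydrazone formation by carbonyl–hydrazine condensation should be clean because only the free NH2 of the 1,1-disubstituted hydrazine can condense, so no azine can form, and KOH removes the water that is released.

Step 2
Reactants: 4 3,4,5,6-tetrabromo-1,2-benzoquinone; 3 formaldehyde dimethylhydrazone
Product: 6 3,4,6-tribromo-5-[(E)-(dimethylhydrazono)methyl]-1,2-benzoquinone, via zwitterionic sigma-adduct 5 (not isolated)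
Conditions: 3 (1.05 equiv) added dropwise to 4, powdered NaHCO3 (3 equiv), 4 Å molecular sieves, CH2Cl2, −78 °C to 0 °C, dark, Ar; filtration and cold concentration, crude 6 taken on directly
Reagents that add atoms: none
Why: Proposed new method: the hydrazone should react as a neutral aza-enamine, its CH2 carbon adding to C5 of 4 (the β-carbon of the O=C1–C6=C5 bromo-enone) to give zwitterion 5, an enolate on O1 with a diazenium side chain; bromide then leaves the sp3 C5 to restore the ortho-quinone, and NaHCO3 removes a CH2 proton to restore the C=N bond. The closest known reaction types are addition–elimination of amines, thiolates and stabilised carbanions on tetrahaloquinones and conjugate addition of formaldehyde dialkylhydrazones to nitroalkenes and enones. No ring closes and no stereocentre is created; the only stereo-element is the hydrazone geometry, expected to be E because the aryl group and NMe2 avoid each other. The step needs attack at C4 or C5 and not at C3, C6 or the carbonyl carbons, which the vinylogous acyl bromide character of C4 and C5 should secure, and these two carbons are exchanged by the symmetry axis of 4, so either gives the same product. It also needs a single substitution, which should be secured because the hydrazone nitrogen lone pair in 6 conjugates with the C1 carbonyl (push–pull), lowering electrophilicity and reduction potential, and is helped by adding one equivalent of 3 slowly to cold 4. Low temperature, a weakly polar solvent and exclusion of light are chosen to disfavour electron transfer from the hydrazone to the quinone and hetero-Diels–Alder addition of the C=N bond across the dione.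

Step 3
Reactants: 6 3,4,6-tribromo-5-[(E)-(dimethylhydrazono)methyl]-1,2-benzoquinone
Product: 7 3,4,6-tribromo-5-[(E)-(dimethylhydrazono)methyl]benzene-1,2-diol
Conditions: Na2S2O4 (3 equiv), EtOAc/H2O, rt, Ar; organic layer dried and concentrated under Ar
Reagents that add atoms: none
Why: Dithionite reduction of a quinone to the dihydroxyarene is fast at room temperature in a two-phase system and should leave the aryl C–Br bonds and the hydrazone C=N bond untouched.

Step 4
Reactants: 7 3,4,6-tribromo-5-[(E)-(dimethylhydrazono)methyl]benzene-1,2-diol
Product: 8 2,3,6-tribromo-4,5-dihydroxybenzaldehyde
Conditions: 37% aq. formaldehyde 1 (10 equiv), 2 M HCl, THF, 45 °C, Ar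
Reagents that add atoms: water, O
Why: This is an acid-catalysed hydrazone hydrolysis run as a transhydrazonation, in which water cleaves the protonated C=N bond and the excess formaldehyde captures the released 1,1-dimethylhydrazine to pull the equilibrium towards the aldehyde, while the fully substituted ring offers no site for hydroxymethylation and the acidic, oxygen-free medium protects the catechol.

**Compound list**

1 | formaldehyde (as paraformaldehyde or 37% aqueous solution) | C=O | starting material
2 | 1,1-dimethylhydrazine | CN(C)N | starting material
3 | formaldehyde dimethylhydrazone | C=NN(C)C | intermediate
4 | 3,4,5,6-tetrabromo-1,2-benzoquinone | O=C1C(=O)C(Br)=C(Br)C(Br)=C1Br | starting material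
5 | zwitterionic sigma-adduct: ring C5 is sp3 and carries Br and CH2–N=N(+)Me2, with the enolate on O1 | C[N+](C)=NCC1(Br)C(Br)=C([O-])C(=O)C(Br)=C1Br | intermediate (not isolated)
6 | 3,4,6-tribromo-5-[(E)-(dimethylhydrazono)methyl]-1,2-benzoquinone | CN(C)/N=C/C1=C(Br)C(=O)C(=O)C(Br)=C1Br | intermediate
7 | 3,4,6-tribromo-5-[(E)-(dimethylhydrazono)methyl]benzene-1,2-diol | CN(C)/N=C/c1c(Br)c(O)c(O)c(Br)c1Br | intermediate
8 | 2,3,6-tribromo-4,5-dihydroxybenzaldehyde | O=Cc1c(Br)c(O)c(O)c(Br)c1Br | target

**Step count**

Total steps: 4. Longest linear sequence: 4 steps (steps 1 to 4).

**Steps most likely to fail**

Step 2 (carries the label "Proposed new method:"). What may go wrong: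
- electron transfer from the electron-rich hydrazone to the strongly oxidising quinone, which would reduce 4 and destroy 3 oxidatively;
- cycloaddition of the C=N bond across the O=C–C=O unit;
- a second substitution at the neighbouring β-carbon.

The fallback uses known chemistry, sets out from 4 and returns to the route at 8. The carbon is brought in as the nitromethane anion, a stabilised carbanion of the type known to displace halide from tetrahaloquinones by addition–elimination. Compound 4 would be treated with nitromethane and K2CO3 in MeCN at −20 to 0 °C and then acidified, to give 3,4,6-tribromo-5-(nitromethyl)-1,2-benzoquinone F1, which may sit as its aci-nitro tautomer. Na2S2O4 in EtOAc/water would reduce this to 3,4,6-tribromo-5-(nitromethyl)benzene-1,2-diol F2. A Nef reaction would then turn the CH2NO2 group into the aldehyde: the nitronate is formed in degassed aqueous NaOH at 0 °C and run into cold 4 M H2SO4 under Ar. This gives 8 without passing through 6 and 7.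

Step 4. What may go wrong: slow or incomplete hydrolysis of a hydrazone flanked by two ortho bromines and conjugated to an electron-rich ring, with oxidation of the catechol during long heating. The fallback sets out from 7 and returns at 8, and activates the hydrazone by quaternisation instead of relying on equilibrium exchange. MeI in MeCN at 40 °C should alkylate the NMe2 nitrogen (the phenols are not alkylated without base) to give (E)-1,1,1-trimethyl-2-[(2,3,6-tribromo-4,5-dihydroxyphenyl)methylidene]hydrazinium iodide F3. This cationic hydrazonium salt should hydrolyse in 1 M HCl/THF at room temperature to 8.

Step 3. What may go wrong: sulfite or bisulfite formed from the dithionite adding to the quinone or displacing a bromide, or re-oxidation of the electron-rich catechol by air during isolation. The fallback sets out from 6 and returns at 8, and traps the catechol as it forms. Reductive acetylation with zinc dust, Ac2O and NaOAc at room temperature should give 3,4,6-tribromo-5-[(E)-(dimethylhydrazono)methyl]-1,2-phenylene diacetate F4, which is stable to air. Treatment with HCl in MeOH and 37% aqueous formaldehyde at 50 °C would then remove both acetates by transesterification and cleave the hydrazone in one operation, to give 8.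

**Further compounds**

F1 | step 2 | 3,4,6-tribromo-5-(nitromethyl)-1,2-benzoquinone | O=C1C(=O)C(Br)=C(C[N+](=O)[O-])C(Br)=C1Br
F2 | step 2 | 3,4,6-tribromo-5-(nitromethyl)benzene-1,2-diol | O=[N+]([O-])Cc1c(Br)c(O)c(O)c(Br)c1Br
F3 | step 4 | (E)-1,1,1-trimethyl-2-[(2,3,6-tribromo-4,5-dihydroxyphenyl)methylidene]hydrazinium iodide | C[N+](C)(C)/N=C/c1c(Br)c(O)c(O)c(Br)c1Br.[I-]
F4 | step 3 | 3,4,6-tribromo-5-[(E)-(dimethylhydrazono)methyl]-1,2-phenylene diacetate | CN(C)/N=C/c1c(Br)c(OC(C)=O)c(OC(C)=O)c(Br)c1Br
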